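The route rests on cutting both bonds that make C11 neopentyl: the C11–C5' bond and the C8–methyl bond are formed together while C8 is still the trigonal α-carbon of an exocyclic enone in ring B. In one flask the extended enolate of a 4-methoxy-5-methylfuroate, which already holds all five cyclopentenone carbons and the ester, adds to the C8 methylene of a trans-decalin C7 ketone and the resulting C7 enolate is methylated on the α face, anti to the axial C9 methyl, to fix quaternary C8. The precursor is an enantiopure 8-methylene-7-oxo decalin made by asymmetric conjugate addition, ring-closing metathesis and reductive methylenation; deoxygenation, furan photooxygenation and aldol closure complete the target.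

Key step: step 11

Remark: locants follow the target (ring A = C1–C5/C10 with the C3=C4 alkene, ring B = C5–C10, C11 = linking CH2, C1'–C5' = cyclopentenone with C1' the ketone and C4' the carbinol; α is the face of H-10, β that of the C5 methyl); the ligand antipodes in steps 1 and 16 are taken as those that deliver the stated configurations.

Step 1
Reactants: 1 2-methylcyclohex-2-en-1-one; 2 isopropenylmagnesium bromide; 3 methyl bromoacetate
Product: 5 methyl 2-[(1S,6S)-1-methyl-2-oxo-6-(prop-1-en-2-yl)cyclohexyl]acetate, via magnesium enolate 4 (not isolated)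
Conditions: Cu(OTf)2 (4 mol %), chiral bidentate hydroxyalkyl-NHC ligand (from its imidazolinium salt, 5 mol %), Et2O, −30 °C; then DMPU, 3, −30 → 0 °C
Reagents that add atoms: none
Why: Copper-catalysed asymmetric conjugate addition of a Grignard reagent to an α-methyl cyclic enone is a known reaction class in which the chiral NHC–copper complex selects the enone face (S configuration at the isopropenyl-bearing carbon, the future C10), and the tetrasubstituted magnesium enolate 4 is then alkylated by the bromoacetate anti to the new neighbouring substituent, which sets the quaternary carbon (future C5) with CH2CO2Me trans to isopropenyl, the relationship that becomes the trans ring fusion.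

Step 2
Reactants: 5 methyl 2-[(1S,6S)-1-methyl-2-oxo-6-(prop-1-en-2-yl)cyclohexyl]acetate
Product: 7 methyl 2-[(1S,6S)-1-methyl-6-(prop-1-en-2-yl)-2-(trifluoromethylsulfonyloxy)cyclohex-2-en-1-yl]acetate, via potassium enolate 6 (not isolated)
Conditions: KN(SiMe3)2, THF, −78 °C; then PhNTf2, −78 → 0 °C
Reagents that add atoms: N-phenylbis(trifluoromethanesulfonimide), O=S(=O)(N(c1ccccc1)S(=O)(=O)C(F)(F)F)C(F)(F)F
Why: Kinetic deprotonation can only occur at the ring CH2 flanking the ketone (the other α-carbon is quaternary and the ester α-protons are far less acidic), and O-sulfonylation of enolate 6 gives the enol triflate (enol triflate formation) without touching a stereocentre.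

Step 3
Reactants: 7 enol triflate
Product: 8 methyl 2-[(1S,6S)-1,2-dimethyl-6-(prop-1-en-2-yl)cyclohex-2-en-1-yl]acetate
Conditions: MeZnCl, Pd(PPh3)4 (5 mol %), THF, 50 °C
Reagents that add atoms: methylzinc chloride, C[Zn]Cl
Why: Negishi cross-coupling of the alkenyl triflate with the methylzinc reagent under zerovalent palladium catalysis installs the C4 methyl group on a double bond whose position (C3=C4) is fixed by the triflate, and the organozinc reagent leaves the ester untouched.

Step 4
Reactants: 8 methyl 2-[(1S,6S)-1,2-dimethyl-6-(prop-1-en-2-yl)cyclohex-2-en-1-yl]acetate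
Product: 9 N-methoxy-N-methyl-2-[(1S,6S)-1,2-dimethyl-6-(prop-1-en-2-yl)cyclohex-2-en-1-yl]acetamide
Conditions: Me(MeO)NH·HCl, i-PrMgCl, THF, −20 → 0 °C
Reagents that add atoms: N,O-dimethylhydroxylamine hydrochloride, CNOC.Cl
Why: The chloromagnesium amide formed in the flask converts the unhindered methyl ester directly into the Weinreb amide (ester aminolysis), and no stereocentre is involved.

Step 5
Reactants: 9 Weinreb amide
Product: 11 1-[(1S,6S)-1,2-dimethyl-6-(prop-1-en-2-yl)cyclohex-2-en-1-yl]but-3-en-2-one, via magnesium hemiaminal chelate 10 (not isolated)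
Conditions: CH2=CHMgBr, THF, −20 → 0 °C; cold aq. HCl quench
Reagents that add atoms: vinylmagnesium bromide, C=C[Mg]Br
Why: Weinreb ketone synthesis, in which the Grignard reagent adds only once because the chelated tetrahedral adduct 10 survives until the acidic quench, which also protonates the liberated amine so that it cannot add to the vinyl ketone.

Step 6
Reactants: 11 vinyl ketone
Product: 12 (4aS,8aS)-4,8,8a-trimethyl-4a,5,6,8a-tetrahydronaphthalen-2(1H)-one (trans-fused dienone; C7 ketone; C8=C9; C3=C4)
Conditions: second-generation Grubbs catalyst (3 mol %), CH2Cl2, 40 °C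
Reagents that add atoms: none
Why: Ring-closing metathesis between the enone vinyl group and the 1,1-disubstituted isopropenyl group closes ring B as a six-membered trisubstituted cyclohexenone with loss of ethene, the trisubstituted ring A alkene being too hindered to take part.

Step 7
Reactants: 12 bicyclic enone
Product: 13 dimethyl(phenyl)silyl enol ether of the (5S,9R,10S)-9β-methyl 7-ketone (silyloxy on C7; C7=C8; H-9α)
Conditions: [(Ph3P)CuH]6 (3 mol %), PhMe2SiH, toluene, rt
Reagents that add atoms: dimethyl(phenyl)silane, C[SiH](C)c1ccccc1
Why: Copper hydride 1,4-reduction (conjugate hydrosilylation) of the β,β-disubstituted enone delivers hydride to C9 from the α face, because the β face of C9 is screened by the syn-axial 5β-methyl group, so that the 9-methyl group ends β (axial, H-9α), and it leaves the C7 enolate regiospecifically as its C7–C8 silyl enol ether.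

Step 8
Reactants: 13 silyl enol ether; 14 iodomethane
Product: 17 fragment 1, (5S,9R,10S)-4,5,9-trimethyl-8-methylene-trans-decal-3-en-7-one (5β-CH3; 9β-CH3; H-10α), via Mannich base 15 (not isolated), via ammonium iodide 16 (not isolated)
Conditions: Me2N=CH2+ I−, CH2Cl2, rt; then 14, MeOH; then aq. NaHCO3, CH2Cl2, rt
Reagents that add atoms: N,N-dimethylmethyleneiminium iodide (Eschenmoser's salt), C[N+](C)=C.[I-]
Why: Mannich reaction of the silyl enol ether with the preformed iminium salt occurs only at C8, and N-methylation followed by mild base-induced E1cB loss of trimethylamine gives the α-methylene ketone (Eschenmoser methylenation) without epimerising C9, which is not enolisable under these conditions; the enone is used at once because α-methylene ketones dimerise on storage.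

Step 9
Reactants: 18 methyl 5-methylfuran-2-carboxylate
Product: 19 methyl 4-bromo-5-methylfuran-2-carboxylate
Conditions: N-bromosuccinimide, DMF, rt, dark
Reagents that add atoms: N-bromosuccinimide, O=C1CCC(=O)N1Br
Why: Electrophilic aromatic bromination goes to C4, the only free position that is ortho to the activating methyl group and not adjacent to the deactivating ester, and the polar radical-free conditions avoid bromination of the methyl group.

Step 10
Reactants: 19 methyl 4-bromo-5-methylfuran-2-carboxylate
Product: 20 methyl 4-methoxy-5-methylfuran-2-carboxylate (fragment 2)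
Conditions: NaOMe, CuBr (15 mol %), MeOH–DMF, 100 °C
Reagents that add atoms: sodium methoxide, C[O-].[Na+]
Why: Ullmann-type C–O coupling in which monovalent copper mediates replacement of the heteroaryl bromide by methoxide, a standard entry to 3-alkoxyfurans, while transesterification by methoxide is degenerate for the methyl ester.

Step 11
Reactants: 20 methyl 4-methoxy-5-methylfuran-2-carboxylate; 17 fragment 1; 14 iodomethane
Product: 23 methyl 4-methoxy-5-{2-[(5S,8R,9R,10S)-4,5,8,9-tetramethyl-7-oxo-trans-decal-3-en-8-yl]ethyl}furan-2-carboxylate (8α-CH3; 9β-CH3), via lithium trienolate 21 (not isolated), via lithium enolate 22 (not isolated)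
Conditions: LiN(i-Pr)2 (1.1 equiv), 20 (1.15 equiv), THF, −78 °C; then 17 (1.0 equiv), −78 °C; then 14 (5 equiv), DMPU, −78 → −20 °C
Reagents that add atoms: none
Why: LiN(i-Pr)2 removes a proton from the 5-methyl group of 20 to give the delocalised trienolate 21 (lateral and not ring metalation, since this anion is conjugated with the ester), whose exocyclic carbon adds 1,4 to the unhindered methylene terminus of enone 17, forming the C11–C5' bond and restoring the aromatic furan. The closest known reaction type is the Michael addition of laterally lithiated aryl and heteroaryl esters (vinylogous ester enolates) to α-methylene ketones and other enones with alkylation of the resulting enolate in the same flask. No ring is closed. The addition leaves lithium enolate 22 with its double bond fixed between C7 and C8, so iodomethane can only alkylate C8, and it does so along the axial trajectory on the α face through a chair-like transition state, anti to the axial 9β-methyl group and remote from the 5β-methyl group, which makes the new methyl axial (α), the furylethyl chain equatorial (β) and C8 the R-configured quaternary centre. The step needs 1,4- instead of 1,2-addition, which the soft delocalised anion and the unsubstituted exocyclic terminus secure, and C-methylation without prior proton transfer, which the regiospecifically formed enolate, excess iodomethane and DMPU at low temperature secure. The 2,5-relationship of ester and side chain on the furan excludes an intramolecular Claisen attack of the enolate on the ester.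

Step 12
Reactants: 23 furylethyl C7 ketone
Product: 24 methyl 5-{2-[(5S,7S,8R,9R,10S)-7-hydroxy-4,5,8,9-tetramethyl-trans-decal-3-en-8-yl]ethyl}-4-methoxyfuran-2-carboxylate (7β-OH; axial)
Conditions: NaBH4, CeCl3·7H2O, MeOH–THF, 0 °C → rt
Reagents that add atoms: none
Why: Borohydride reduction under Luche-type conditions reduces the hindered ketone but not the heteroaromatic ester, hydride entering from the α face because the β face of C7 is blocked by the syn-axial methyl groups on C5 and C9, which should give mainly the axial 7β-alcohol; the configuration of this carbinol is immaterial since it is removed in step 14.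

Step 13
Reactants: 24 C7 alcohol; 14 iodomethane
Product: 27 O-[(7S)-decalin-7-yl] S-methyl dithiocarbonate of 24 (xanthate), via sodium alkoxide 25 (not isolated), via sodium xanthate 26 (not isolated)
Conditions: NaH, imidazole (cat.), THF, 0 °C → rt; CS2; then 14
Reagents that add atoms: carbon disulfide, S=C=S
Why: Xanthate formation (first stage of the Barton–McCombie deoxygenation), in which alkoxide 25 adds to carbon disulfide, a small linear electrophile that tolerates the crowded axial position where acylating agents would fail, and S-methylation of xanthate salt 26 gives the O-alkyl S-methyl dithiocarbonate.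

Step 14
Reactants: 27 xanthate
Product: 28 methyl 4-methoxy-5-{2-[(5S,8R,9R,10S)-4,5,8,9-tetramethyl-trans-decal-3-en-8-yl]ethyl}furan-2-carboxylate
Conditions: Bu3SnH (0.2 M), AIBN (cat.), toluene, 100 °C
Reagents that add atoms: none
Why: Barton–McCombie deoxygenation, in which the stannyl radical adds to the thiocarbonyl group, β-scission releases the secondary C7 radical and hydrogen transfer from the concentrated tin hydride outruns any cyclisation onto the furan, giving the C7 methylene group without affecting other stereocentres.

Step 15
Reactants: 28 deoxygenated furan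
Product: 30 methyl (3E)-4-methoxy-2,5-dioxo-7-[(5S,8R,9R,10S)-4,5,8,9-tetramethyl-trans-decal-3-en-8-yl]hept-3-enoate (the two ketone carbons cis on the double bond), via furan endoperoxide 29 (not isolated)
Conditions: O2, visible light, tetraphenylporphyrin (cat.), CH2Cl2, −78 °C; then Me2S, −78 °C → rt; used crude
Reagents that add atoms: dioxygen, O=O
Why: Photosensitised singlet oxygen adds across the 2,5-positions of the electron-rich 3-methoxyfuran ([4+2] cycloaddition) faster than it undergoes the ene reaction with the hindered ring A alkene at −78 °C, and reduction of endoperoxide 29 with dimethyl sulfide unmasks the ene-trione with the cis geometry inherited from the furan ring.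

Step 16
Reactants: 30 cis ene-trione
Product: 31 Dysidenone B, methyl (1R,5S)-1-hydroxy-3-methoxy-4-oxo-5-{[(5S,8R,9R,10S)-4,5,8,9-tetramethyl-trans-decal-3-en-8-yl]methyl}cyclopent-2-ene-1-carboxylate
Conditions: Cu(OTf)2 (10 mol %), (R,R)-2,2'-isopropylidenebis(4-tert-butyl-2-oxazoline) (11 mol %), i-Pr2NEt (10 mol %), CH2Cl2, −40 °C
Reagents that add atoms: none
Why: Proposed new method: two-point binding of the C4' keto ester to the chiral divalent copper bisoxazoline Lewis acid activates the ketone and screens one of its faces while the amine reversibly enolises the C1' ketone towards C5', and the tethered enol closes the five-membered ring by a 5-(enolendo)-exo-trig aldol addition; the closest known reaction types are the Cu(OTf)2–bisoxazoline-catalysed aldol and ene additions to α-keto esters and the base-mediated aldol closure of cis-enediones to 4-hydroxycyclopent-2-enones; the ligand antipode fixes C4' (the (R,R)-ligand is expected to give 4'R by analogy with additions to pyruvate esters), and C5' is set in the same event because the bulky chelate occupies the exo sector of the forming ring and steers the C5' side chain to the face of the ester, trans to the new hydroxyl, the low temperature suppressing retro-aldol equilibration.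

Compound list
1 | 2-methylcyclohex-2-en-1-one | CC1=CCCCC1=O | starting material
2 | isopropenylmagnesium bromide (prop-1-en-2-ylmagnesium bromide) | CC(=C)[Mg]Br | starting material
3 | methyl bromoacetate | COC(=O)CBr | starting material
4 | bromomagnesium (3S)-2-methyl-3-(prop-1-en-2-yl)cyclohex-1-en-1-olate | CC1=C(O[Mg]Br)CCC[C@H]1C(C)=C | intermediate
5 | methyl 2-[(1S,6S)-1-methyl-2-oxo-6-(prop-1-en-2-yl)cyclohexyl]acetate | COC(=O)C[C@]1(C)C(=O)CCC[C@H]1C(C)=C | intermediate
6 | potassium (5S,6S)-6-(2-methoxy-2-oxoethyl)-6-methyl-5-(prop-1-en-2-yl)cyclohex-1-en-1-olate (enolate of 5) | COC(=O)C[C@]1(C)C(O[K])=CCC[C@H]1C(C)=C | intermediate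
7 | methyl 2-[(1S,6S)-1-methyl-6-(prop-1-en-2-yl)-2-(trifluoromethylsulfonyloxy)cyclohex-2-en-1-yl]acetate | COC(=O)C[C@]1(C)C(OS(=O)(=O)C(F)(F)F)=CCC[C@H]1C(C)=C | intermediate
8 | methyl 2-[(1S,6S)-1,2-dimethyl-6-(prop-1-en-2-yl)cyclohex-2-en-1-yl]acetate | COC(=O)C[C@]1(C)C(C)=CCC[C@H]1C(C)=C | intermediate
9 | N-methoxy-N-methyl-2-[(1S,6S)-1,2-dimethyl-6-(prop-1-en-2-yl)cyclohex-2-en-1-yl]acetamide | CON(C)C(=O)C[C@]1(C)C(C)=CCC[C@H]1C(C)=C | intermediate
10 | bromomagnesium hemiaminal from 9 and the vinyl Grignard reagent (tetrahedral chelate; carbinolamine carbon unassigned) | C=CC(O[Mg]Br)(N(C)OC)C[C@]1(C)C(C)=CCC[C@H]1C(C)=C | intermediate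
11 | 1-[(1S,6S)-1,2-dimethyl-6-(prop-1-en-2-yl)cyclohex-2-en-1-yl]but-3-en-2-one | C=CC(=O)C[C@]1(C)C(C)=CCC[C@H]1C(C)=C | intermediate
12 | (4aS,8aS)-4,8,8a-trimethyl-4a,5,6,8a-tetrahydronaphthalen-2(1H)-one | CC1=CC(=O)C[C@]2(C)C(C)=CCC[C@@H]12 | intermediate
13 | dimethyl(phenyl)silyl enol ether of the (5S,9R,10S)-9β-methyl 7-ketone (C7=C8; H-9α) | C1=C(O[Si](C)(C)c3ccccc3)C[C@]2(C)C(C)=CCC[C@H]2[C@H]1C | intermediate
14 | iodomethane | CI | starting material
15 | 8-(dimethylaminomethyl) 7-ketone (Mannich base; C8 configuration immaterial, drawn 8α-CH2N) | CN(C)C[C@@H]1C(=O)C[C@]2(C)C(C)=CCC[C@H]2[C@H]1C | intermediate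
16 | trimethylammonium iodide of 15 | C[N+](C)(C)C[C@@H]1C(=O)C[C@]2(C)C(C)=CCC[C@H]2[C@H]1C.[I-] | intermediate
17 | fragment 1, (5S,9R,10S)-4,5,9-trimethyl-8-methylene-trans-decal-3-en-7-one | C=C1C(=O)C[C@]2(C)C(C)=CCC[C@H]2[C@H]1C | intermediate
18 | methyl 5-methylfuran-2-carboxylate | COC(=O)c1ccc(C)o1 | starting material
19 | methyl 4-bromo-5-methylfuran-2-carboxylate | COC(=O)c1cc(Br)c(C)o1 | intermediate
20 | methyl 4-methoxy-5-methylfuran-2-carboxylate (fragment 2) | COC(=O)c1cc(OC)c(C)o1 | intermediate
21 | lithium trienolate of 20 (O-lithio form; exocyclic methylene on C5 of the furan) | COC(O[Li])=C1C=C(OC)C(=C)O1 | intermediate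
22 | lithium C7 enolate of the conjugate adduct (C7=C8; furylethyl on C8) | COC(=O)c1cc(OC)c(CCC2=C(O[Li])C[C@]3(C)C(C)=CCC[C@H]3[C@H]2C)o1 | intermediate
23 | methyl 4-methoxy-5-{2-[(5S,8R,9R,10S)-4,5,8,9-tetramethyl-7-oxo-trans-decal-3-en-8-yl]ethyl}furan-2-carboxylate | COC(=O)c1cc(OC)c(CC[C@@]2(C)C(=O)C[C@]3(C)C(C)=CCC[C@H]3[C@H]2C)o1 | intermediate
24 | 7β-alcohol (7S) of 23 | COC(=O)c1cc(OC)c(CC[C@@]2(C)[C@@H](O)C[C@]3(C)C(C)=CCC[C@H]3[C@H]2C)o1 | intermediate
25 | sodium alkoxide of 24 | COC(=O)c1cc(OC)c(CC[C@@]2(C)[C@@H](O[Na])C[C@]3(C)C(C)=CCC[C@H]3[C@H]2C)o1 | intermediate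
26 | sodium O-alkyl dithiocarbonate of 24 | COC(=O)c1cc(OC)c(CC[C@@]2(C)[C@@H](OC(=S)S[Na])C[C@]3(C)C(C)=CCC[C@H]3[C@H]2C)o1 | intermediate
27 | O-alkyl S-methyl dithiocarbonate (xanthate) of 24 | COC(=O)c1cc(OC)c(CC[C@@]2(C)[C@@H](OC(=S)SC)C[C@]3(C)C(C)=CCC[C@H]3[C@H]2C)o1 | intermediate
28 | methyl 4-methoxy-5-{2-[(5S,8R,9R,10S)-4,5,8,9-tetramethyl-trans-decal-3-en-8-yl]ethyl}furan-2-carboxylate | COC(=O)c1cc(OC)c(CC[C@@]2(C)CC[C@]3(C)C(C)=CCC[C@H]3[C@H]2C)o1 | intermediate
29 | 2,5-endoperoxide of furan 28 (2,3,7-trioxabicyclo[2.2.1]hept-5-ene; bridgehead configuration unassigned) | COC(=O)C12OOC(CC[C@@]3(C)CC[C@]4(C)C(C)=CCC[C@H]4[C@H]3C)(O1)C(OC)=C2 | intermediate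
30 | methyl (3E)-4-methoxy-2,5-dioxo-7-[(5S,8R,9R,10S)-4,5,8,9-tetramethyl-trans-decal-3-en-8-yl]hept-3-enoate (cis ene-trione) | COC(=O)C(=O)/C=C(OC)\C(=O)CC[C@@]1(C)CC[C@]2(C)C(C)=CCC[C@H]2[C@H]1C | intermediate
31 | Dysidenone B, (4'R,5'S) | COC(=O)[C@@]1(O)C=C(OC)C(=O)[C@H]1C[C@@]1(C)CC[C@]2(C)C(C)=CCC[C@H]2[C@H]1C | target

Total step count: 16. Longest linear sequence: 14 steps (steps 1–8, then 11–16); steps 9–10 make fragment 2 on a side branch.

Steps most likely to fail

Step 16. The copper complex may discriminate poorly between the faces of the C4' ketone, or closure may run through the other enol geometry or an amine-only background pathway, so that diastereomeric cyclopentenones form; the cis ene-trione may also isomerise to the trans form, which cannot close. The fallback sets out from 30 and comes back at 31. Ene-trione 30 is cyclised with catalytic Et3N in CH2Cl2 at 0 °C, the established base-mediated aldol closure of cis-enediones to 4-hydroxycyclopent-2-enones, without stereochemical guidance. This should give 31 together with its (4'S,5'R) diastereomer F1, its C5' epimer (4'R,5'R) F2 and the (4'S,5'S) isomer F3. Compound 31 is separated by preparative HPLC, and the other isomers are resubmitted to the amine, which re-establishes the mixture by C5' epimerisation and retro-aldol/aldol, so that material can be cycled.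

Step 11. The furylmethyl anion may act as a base towards the enone (γ-deprotonation) or add 1,2, and the hindered tetrasubstituted enolate may be protonated or O-methylated before C-methylation. The fallback sets out from 20 and 17 and comes back at 23. Trienolate 21 is quenched with Me3SiCl to give the C-silylated furan methyl 4-methoxy-5-[(trimethylsilyl)methyl]furan-2-carboxylate F4. Fluoride-triggered conjugate addition of F4 to 17 (Bu4N+ Ph3SiF2−, cat., THF, −78 → 0 °C), a desilylative Michael addition of a benzylic-type silane that needs no strong base in the presence of the enone, should give the trimethylsilyl enol ether of the adduct F5. MeLi (THF, 0 °C) converts F5 into the amine-free lithium enolate 22, which is methylated with 14 and DMPU to 23 under the same facial control.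

Step 1. Enantioselectivity may be insufficient with the sp2-hybridised Grignard reagent, even though addition and alkylation proceed. The fallback sets out from 1, 2 and 3 and comes back at 5. The addition–alkylation is run with CuBr·SMe2 and no chiral ligand to give racemic 5, and saponification (LiOH, THF–H2O) gives 2-[(1S,6S)-1-methyl-2-oxo-6-(prop-1-en-2-yl)cyclohexyl]acetic acid F6 as the racemate. Crystallisation of its 1-phenylethylammonium salt F7 (from whichever enantiomer of the amine gives the less soluble salt with the needed acid) and acidification return enantiopure F6, which 14 and K2CO3 in DMF re-esterify to 5.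

Further compounds
F1 | step 16 | (4'S,5'R) diastereomer of 31 | COC(=O)[C@]1(O)C=C(OC)C(=O)[C@@H]1C[C@@]1(C)CC[C@]2(C)C(C)=CCC[C@H]2[C@H]1C
F2 | step 16 | (4'R,5'R) diastereomer of 31 (C5' epimer) | COC(=O)[C@@]1(O)C=C(OC)C(=O)[C@@H]1C[C@@]1(C)CC[C@]2(C)C(C)=CCC[C@H]2[C@H]1C
F3 | step 16 | (4'S,5'S) diastereomer of 31 (C4' epimer) | COC(=O)[C@]1(O)C=C(OC)C(=O)[C@H]1C[C@@]1(C)CC[C@]2(C)C(C)=CCC[C@H]2[C@H]1C
F4 | step 11 | methyl 4-methoxy-5-[(trimethylsilyl)methyl]furan-2-carboxylate | COC(=O)c1cc(OC)c(C[Si](C)(C)C)o1
F5 | step 11 | trimethylsilyl enol ether of the conjugate adduct (C7=C8; furylethyl on C8) | COC(=O)c1cc(OC)c(CCC2=C(O[Si](C)(C)C)C[C@]3(C)C(C)=CCC[C@H]3[C@H]2C)o1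
F6 | step 1 | 2-[(1S,6S)-1-methyl-2-oxo-6-(prop-1-en-2-yl)cyclohexyl]acetic acid | OC(=O)C[C@]1(C)C(=O)CCC[C@H]1C(C)=C
F7 | step 1 | 1-phenylethylammonium salt of F6 (the structure does not show the hand of the amine) | [O-]C(=O)C[C@]1(C)C(=O)CCC[C@H]1C(C)=C.CC([NH3+])c1ccccc1
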